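The route cuts ring C at C2. That carbon is at the carboxylic oxidation level and its three heavy-atom neighbours are O1, C3 and C1' of ring B, so it can be delivered as carbon monoxide. One palladium-catalysed operation joins the ring B aryl bromide, CO and an o-hydroxyaryl benzyloxymethyl ketone (ring A with C3 and C4). Aroylation of the phenol, O→C aroyl shift and cyclodehydration form C1'–C2, C2–C3 and O1–C2. The ketone carries a single free phenol, O8 as a methoxymethyl acetal, O3 and O5 as benzyl ethers and O7 as the methyl ether. The end game is then only acetal cleavage, acetylation and hydrogenolysis.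

Key step: step 8

Remarks on the chemistry: compounds 1, 6, 12 and 14 and all reagents are taken as purchased. Species that exist only bound to the palladium catalyst are described in words and are not numbered. Diketone 16 is drawn as the diketo tautomer; its central carbon is enolisable and no configuration is implied. The target has no stereocentre.

Step 1
Reactants: 1 3,4-dihydroxy-5-methoxybenzaldehyde (5-hydroxyvanillin)
Product: 2 3-methoxy-4,5-bis(methoxymethoxy)benzaldehyde
Conditions: MOMCl (2.6 equiv), K2CO3, acetone, 0 °C → reflux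
Reagents that add atoms: chloromethyl methyl ether, COCCl
Why: Williamson-type O-alkylation of both catechol hydroxyls with the reactive α-chloro ether should give the bis-acetal, which masks O8 and the future ring-closing oxygen and supplies the directing group for step 4.

Step 2
Reactants: 2 3-methoxy-4,5-bis(methoxymethoxy)benzaldehyde
Product: 4 3-methoxy-4,5-bis(methoxymethoxy)phenol, via aryl formate 3 (not isolated)
Conditions: mCPBA, CH2Cl2, 0 °C → rt; aq. NaHCO3 wash; then K2CO3 (cat.), MeOH, rt
Reagents that add atoms: 3-chloroperoxybenzoic acid, OOC(=O)c1cccc(Cl)c1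
Why: Baeyer–Villiger oxidation of an electron-rich benzaldehyde, in which the aryl group activated by the para acetal oxygen migrates to oxygen, should give formate 3, and its methanolysis frees the phenol that becomes O5.

Step 3
Reactants: 4 3-methoxy-4,5-bis(methoxymethoxy)phenol
Product: 5 5-(benzyloxy)-1-methoxy-2,3-bis(methoxymethoxy)benzene
Conditions: BnBr, K2CO3, DMF, rt
Reagents that add atoms: benzyl bromide, BrCc1ccccc1
Why: Williamson etherification of the only free phenol fixes O5 as a benzyl ether that stays in place until the final hydrogenolysis.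

Step 4
Reactants: 5 5-(benzyloxy)-1-methoxy-2,3-bis(methoxymethoxy)benzene; 6 2-(benzyloxy)-N-methoxy-N-methylacetamide
Product: 8 2-(benzyloxy)-1-[6-(benzyloxy)-4-methoxy-2,3-bis(methoxymethoxy)phenyl]ethan-1-one, via aryllithium 7 (not isolated)
Conditions: n-BuLi, THF, −40 → −10 °C; then 6, −78 °C → rt; aq. NH4Cl
Reagents that add atoms: none
Why: Directed ortho-metalation followed by Weinreb ketone synthesis should work because the ring C–H flanked by the acetal oxygen and the benzyloxy group is removed under coordination control and the aryllithium acylates the N-methoxy-N-methylamide only once, stopping at the ketone.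

Step 5
Reactants: 8 2-(benzyloxy)-1-[6-(benzyloxy)-4-methoxy-2,3-bis(methoxymethoxy)phenyl]ethan-1-one
Product: 9 2-(benzyloxy)-1-[6-(benzyloxy)-2,3-dihydroxy-4-methoxyphenyl]ethan-1-one
Conditions: HCl (3 M in MeOH), THF, 45 °C
Reagents that add atoms: none

Why: Acid-catalysed acetal exchange with methanol removes both methoxymethyl groups, while the aryl and alkyl benzyl ethers are stable to dilute HCl.

Step 6
Reactants: 9 2-(benzyloxy)-1-[6-(benzyloxy)-2,3-dihydroxy-4-methoxyphenyl]ethan-1-one
Product: 11 2-(benzyloxy)-1-[6-(benzyloxy)-2-hydroxy-4-methoxy-3-(methoxymethoxy)phenyl]ethan-1-one, via disodium catecholate 10 (not isolated)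
Conditions: NaH (2.1 equiv), DMF, 0 °C; then MOMCl (1.0 equiv), 0 °C → rt; aq. NH4Cl
Reagents that add atoms: chloromethyl methyl ether, COCCl
Why: Regioselective O-alkylation of a catechol dianion should place the acetal on the phenoxide remote from the ketone, which is not conjugated with or chelated by the carbonyl and is therefore the more nucleophilic, leaving the ketone-flanked phenol free for ring closure.

Step 7
Reactants: 12 4-bromobenzene-1,2-diol (4-bromocatechol)
Product: 13 4-bromo-1,2-bis(benzyloxy)benzene
Conditions: BnBr (2.3 equiv), K2CO3, DMF, 60 °C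
Reagents that add atoms: benzyl bromide, BrCc1ccccc1
Why: Twofold Williamson etherification of the catechol proceeds without touching the aryl bromide, which is inert to carbonate and benzyl bromide.

Step 8
Reactants: 11 2-(benzyloxy)-1-[6-(benzyloxy)-2-hydroxy-4-methoxy-3-(methoxymethoxy)phenyl]ethan-1-one; 13 4-bromo-1,2-bis(benzyloxy)benzene; 14 carbon monoxide
Product: 17 3,5-bis(benzyloxy)-2-[3,4-bis(benzyloxy)phenyl]-7-methoxy-8-(methoxymethoxy)-4H-chromen-4-one, via aryl ester 15 (not isolated), via 1,3-diketone 16 (not isolated)
Conditions: Pd(OAc)2 (2 mol %), 1,4-bis(diphenylphosphino)butane (4 mol %), DBU (3 equiv), CO (10 bar), DMSO, 120 °C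
Reagents that add atoms: none
Why: Zerovalent palladium, formed in situ from Pd(OAc)2 and the bisphosphine, inserts into the C–Br bond of 13 and takes up CO to give the aroylpalladium bromide ArC(O)PdBr, which is intercepted by the DBU-generated phenoxide of 11 to release ester 15 and return zerovalent palladium. DBU then removes a proton from the CH2 lying between the ketone and the benzyloxy group, and the enolate attacks the neighbouring ester in an intramolecular Claisen-type O→C aroyl shift (Baker–Venkataraman rearrangement) to give 1,3-diketone 16. The freed phenoxide adds to the aryl ketone carbonyl in a 6-exo-trig closure, and loss of water from the hemiketal completes ring C as the chromen-4-one. The closest known reaction type is the palladium-catalysed carbonylative synthesis of flavones from aryl bromides, CO and 2-hydroxyacetophenones, here run on an α-alkoxy ketone so that C3 emerges already oxygenated. No stereocentre is formed. The step needs chemoselectivity (carbonylative rather than direct C–O coupling, and a single mode of ring closure), which CO pressure and the substrate secure, since 11 has one free phenol (O5 benzylated, O8 acetalised) and one enolisable carbon.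

Step 9
Reactants: 17 3,5-bis(benzyloxy)-2-[3,4-bis(benzyloxy)phenyl]-7-methoxy-8-(methoxymethoxy)-4H-chromen-4-one
Product: 18 3,5-bis(benzyloxy)-2-[3,4-bis(benzyloxy)phenyl]-8-hydroxy-7-methoxy-4H-chromen-4-one
Conditions: HCl (2 M in MeOH), THF, 40 °C
Reagents that add atoms: none

Why: Acid-catalysed acetal methanolysis should remove the methoxymethyl group from O8 alone, since the benzyl ethers and the chromenone tolerate dilute HCl at this temperature.

Step 10
Reactants: 18 3,5-bis(benzyloxy)-2-[3,4-bis(benzyloxy)phenyl]-8-hydroxy-7-methoxy-4H-chromen-4-one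
Product: 19 3,5-bis(benzyloxy)-2-[3,4-bis(benzyloxy)phenyl]-7-methoxy-4-oxo-4H-chromen-8-yl acetate
Conditions: Ac2O, pyridine, DMAP (cat.), CH2Cl2, 0 °C → rt
Reagents that add atoms: acetic anhydride, CC(=O)OC(C)=O
Why: Nucleophile-catalysed O-acylation of the single free hydroxyl, the one on C8, places the acetate exactly where the target carries it.

Step 11
Reactants: 19 3,5-bis(benzyloxy)-2-[3,4-bis(benzyloxy)phenyl]-7-methoxy-4-oxo-4H-chromen-8-yl acetate
Product: 20 2-(3,4-dihydroxyphenyl)-3,5-dihydroxy-7-methoxy-4-oxo-4H-chromen-8-yl acetate (gossypetin 7-methyl ether 8-acetate)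
Conditions: H2 (1 atm), 10% Pd/C, EtOAc–THF, rt
Reagents that add atoms: none

Why: Catalytic hydrogenolysis of the four benzyl ethers frees O3, O5, O3' and O4' under neutral conditions that should leave the aryl acetate, the methyl ether and the C2–C3 double bond intact, and no free hydroxyl adjoins O8 to invite acetyl migration.

Compound list
1 | 3,4-dihydroxy-5-methoxybenzaldehyde (5-hydroxyvanillin) | COc1cc(C=O)cc(O)c1O | starting material
2 | 3-methoxy-4,5-bis(methoxymethoxy)benzaldehyde | COCOc1cc(C=O)cc(OC)c1OCOC | intermediate
3 | 3-methoxy-4,5-bis(methoxymethoxy)phenyl formate | COCOc1cc(OC=O)cc(OC)c1OCOC | intermediate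
4 | 3-methoxy-4,5-bis(methoxymethoxy)phenol | COCOc1cc(O)cc(OC)c1OCOC | intermediate
5 | 5-(benzyloxy)-1-methoxy-2,3-bis(methoxymethoxy)benzene | COCOc1cc(OCc2ccccc2)cc(OC)c1OCOC | intermediate
6 | 2-(benzyloxy)-N-methoxy-N-methylacetamide | CON(C)C(=O)COCc1ccccc1 | starting material
7 | [6-(benzyloxy)-4-methoxy-2,3-bis(methoxymethoxy)phenyl]lithium | COCOc1c([Li])c(OCc2ccccc2)cc(OC)c1OCOC | intermediate
8 | 2-(benzyloxy)-1-[6-(benzyloxy)-4-methoxy-2,3-bis(methoxymethoxy)phenyl]ethan-1-one | COCOc1c(OCOC)c(OC)cc(OCc2ccccc2)c1C(=O)COCc1ccccc1 | intermediate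
9 | 2-(benzyloxy)-1-[6-(benzyloxy)-2,3-dihydroxy-4-methoxyphenyl]ethan-1-one | COc1cc(OCc2ccccc2)c(C(=O)COCc2ccccc2)c(O)c1O | intermediate
10 | disodium 4-(benzyloxy)-3-[(benzyloxy)acetyl]-6-methoxybenzene-1,2-bis(olate) | [Na+].[Na+].COc1cc(OCc2ccccc2)c(C(=O)COCc2ccccc2)c([O-])c1[O-] | intermediate
11 | 2-(benzyloxy)-1-[6-(benzyloxy)-2-hydroxy-4-methoxy-3-(methoxymethoxy)phenyl]ethan-1-one | COCOc1c(OC)cc(OCc2ccccc2)c(C(=O)COCc2ccccc2)c1O | intermediate
12 | 4-bromobenzene-1,2-diol (4-bromocatechol) | Oc1ccc(Br)cc1O | starting material
13 | 4-bromo-1,2-bis(benzyloxy)benzene | Brc1ccc(OCc2ccccc2)c(OCc2ccccc2)c1 | intermediate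
14 | carbon monoxide | [C-]#[O+] | starting material
15 | 2-[(benzyloxy)acetyl]-3-(benzyloxy)-5-methoxy-6-(methoxymethoxy)phenyl 3,4-bis(benzyloxy)benzoate | COCOc1c(OC)cc(OCc2ccccc2)c(C(=O)COCc2ccccc2)c1OC(=O)c1ccc(OCc2ccccc2)c(OCc2ccccc2)c1 | intermediate
16 | 2-(benzyloxy)-1-[6-(benzyloxy)-2-hydroxy-4-methoxy-3-(methoxymethoxy)phenyl]-3-[3,4-bis(benzyloxy)phenyl]propane-1,3-dione | COCOc1c(OC)cc(OCc2ccccc2)c(C(=O)C(OCc2ccccc2)C(=O)c2ccc(OCc3ccccc3)c(OCc3ccccc3)c2)c1O | intermediate
17 | 3,5-bis(benzyloxy)-2-[3,4-bis(benzyloxy)phenyl]-7-methoxy-8-(methoxymethoxy)-4H-chromen-4-one | COCOc1c(OC)cc(OCc2ccccc2)c2c(=O)c(OCc3ccccc3)c(-c3ccc(OCc4ccccc4)c(OCc4ccccc4)c3)oc12 | intermediate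
18 | 3,5-bis(benzyloxy)-2-[3,4-bis(benzyloxy)phenyl]-8-hydroxy-7-methoxy-4H-chromen-4-one | COc1cc(OCc2ccccc2)c2c(=O)c(OCc3ccccc3)c(-c3ccc(OCc4ccccc4)c(OCc4ccccc4)c3)oc2c1O | intermediate
19 | 3,5-bis(benzyloxy)-2-[3,4-bis(benzyloxy)phenyl]-7-methoxy-4-oxo-4H-chromen-8-yl acetate | COc1cc(OCc2ccccc2)c2c(=O)c(OCc3ccccc3)c(-c3ccc(OCc4ccccc4)c(OCc4ccccc4)c3)oc2c1OC(C)=O | intermediate
20 | 2-(3,4-dihydroxyphenyl)-3,5-dihydroxy-7-methoxy-4-oxo-4H-chromen-8-yl acetate | COc1cc(O)c2c(=O)c(O)c(-c3ccc(O)c(O)c3)oc2c1OC(C)=O | target

Total step count: 11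
Longest linear sequence: 10 steps (steps 1–6, then 8–11); step 7 is the only branch.

Steps most likely to fail

Step 8. On this hindered, doubly ortho-substituted phenol, CO uptake, aroyl transfer and ring closure may not keep pace. The sequence could then stall at the ester stage, or divert to direct C–O coupling or loss of bromine from 13. The fallback sets out from 11 and brings in the C2 carbon without palladium. Commercial 3,4-bis(benzyloxy)benzoic acid is converted with oxalyl chloride into 3,4-bis(benzyloxy)benzoyl chloride F1, which acylates 11 in pyridine to give 15. KOH in pyridine then effects the Baker–Venkataraman shift to 16, and warming with DBU in DMSO (or catalytic p-TsOH in toluene) closes ring C. The fallback comes back to the route at 17.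

Step 4. Proton transfer to the hindered aryllithium 7 may outrun acyl transfer and return 5. The proton could come from the α-CH2 of amide 6 or, on warming, from the benzylic CH2 of the neighbouring ether. The fallback sets out from 5. Compound 7 is generated as before but trapped at −78 °C with commercial benzyloxyacetaldehyde, a much faster electrophile, to give racemic 2-(benzyloxy)-1-[6-(benzyloxy)-4-methoxy-2,3-bis(methoxymethoxy)phenyl]ethan-1-ol F2. Oxidation of this benzylic alcohol with Dess–Martin periodinane comes back to the route at 8.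

Step 6. Alkylation of the dianion may also occur at the ketone-flanked oxygen, or twice, eroding the regioselectivity. The fallback sets out from 8 and differentiates the two acetals by selective removal instead of selective introduction. The acetal next to the ketone is the more labile, because the departing phenol is conjugated with and hydrogen-bonded to the carbonyl. Brief exposure of 8 to dilute HCl in MeOH at 0 °C → rt (or to MgBr2·OEt2 in Et2O) should cleave it alone. This comes back to the route at 11, bypassing 9 and 10, and makes no new compound (F0).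

Further compounds
F1 | step 8 | 3,4-bis(benzyloxy)benzoyl chloride | O=C(Cl)c1ccc(OCc2ccccc2)c(OCc2ccccc2)c1
F2 | step 4 | rac-2-(benzyloxy)-1-[6-(benzyloxy)-4-methoxy-2,3-bis(methoxymethoxy)phenyl]ethan-1-ol | COCOc1c(C(O)COCc2ccccc2)c(OCc2ccccc2)cc(OC)c1OCOC
F0 | step 6 | none | none
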